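## The problem

The target is a ten-membered carbocycle (C1–C10) whose C5 and C10 are joined by an ether oxygen, giving an 11-oxabicyclo[4.4.1]undecane made of two oxepanes: ring A (C1–C4) and ring B (C6–C9). Ring B carries a trans-fused α-methylene-γ-lactone across C7/C8 (oxygen on C8) and an isovalerate on C9; ring A carries only the C4 methyl, and C10 is a fully substituted ether carbon. There are six stereocentres (C4, C5, C7, C8, C9, C10). The one-atom bridge forces C5 and C10 to be cis, so the real task is to relate that bridge to the other four. The C9 oxygen, the C7 carbon substituent and the C4 methyl lie on the face turned toward the bridge (called the bridge face below), whereas the C8 oxygen and the C4 hydrogen point into the cleft between rings A and B. External reagents reach a bicyclo[4.4.1] skeleton from the bridge face, which suits C9 and C7; the C8 oxygen and the C4 hydrogen therefore have to arrive by inversion or by intramolecular delivery. The α-methylene lactone will not survive hydrogenation, hydroxide or nucleophiles, so it is made last; the C10 tertiary ether ionises in strong acid, and the hindered isovalerate is placed only after the last saponification. The feature that makes the key step possible is the one-atom bridge between C5 and C10 with a four-carbon arm on each side: with a carbonyl carbon (Cb) in place of the oxygen this is the adduct of a tropone and a butadiene, the C4 and C10 methyls being those of 2,6-dimethyltropone and the C9 oxygen the terminal oxygen of a 1-acyloxydiene.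

## Retrosynthesis

**Methylene last.** Cutting C11=C13 of 31 leads to the saturated lactone 28. The forward step must enolise a γ-lactone in the presence of the isovalerate; the lactone is the more acidic ester by several pKa units.

**Ether bridge from a transannular hemiketal.** The C5–H bond of 28 is traced to hemiketal 27, and the C5–O bond to attack of the C10 hydroxyl on a C5 ketone (26). The ketone comes from alcohol 25 and this from carboxylic acid 22 by excision of Cb. This is longer than a direct decarboxylative etherification at C5, but an unstabilised secondary cation in a ten-membered ring invites transannular hydride shifts, and every step used here is an established reaction type. The forward reduction can only deliver hydride to the outside of the bridgehead, so C5 is fixed by C10.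

**C9 ester and C4 hydrogen in the monocycle.** Removing the isovalerate (20) from 22 gives 19, and removing H2 from C3–C4 gives the cyclodecene acid 18. In every bicyclo[4.4.1] intermediate the open face of C3=C4 is the bridge face; hydrogen added there would leave the C4 methyl in the cleft, which is the C4 epimer. In monocyclic 18 the C5 carboxyl is the only substituent next to the alkene. 1,3-Allylic strain fixes the C4–C5 rotamer, and a carboxyl-directed hydrogenation should place H4 cis to H5, which is the required arrangement. This is why the trisubstituted alkene is carried through the bridge cleavage.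

**Bridge opened by Baeyer–Villiger oxidation.** Acid 18 comes from bridging lactone 16 and this from ketone 14 by insertion of oxygen into the Cb–C10 bond with retention. C3=C4 must survive, so a silyl peroxide is used in place of a peracid. The C1=C2 alkene is removed beforehand (13 to 14), otherwise the new C10–O bond would be a doubly allylic tertiary ester.

**Ring B from an epoxy acid.** The trans-lactone and the C9 hydroxyl of 13 are disconnected to an 8,9-epoxide on the bridge face, opened at C8 with inversion by the C7 acetic acid side chain (12). The epoxide comes from iodolactone 11, and this from the γ,δ-unsaturated acid 10. Iodolactonisation is chosen over direct epoxidation because it picks out C8=C9 in the presence of the ring A diene and guarantees the epoxide face. These steps precede the bridge cleavage because the later free C10 hydroxyl would otherwise sit next to the epoxide.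

**C7–C11 by Ireland–Claisen rearrangement.** Acid 10 is traced to allylic acetate 7. The rearrangement moves the two acetate carbons (C11, C12) from the C9 oxygen to C7 on the same face and shifts the alkene to C8=C9. No carbon has to be brought in from outside, and the face is set by the cycloaddition.

**Key disconnection.** After resolution (7 from racemic 6), cutting C5–C6 and C9–C10 gives 2,6-dimethyltropone 4 and (E)-1-acetoxybuta-1,3-diene 5. One thermal [6+4] step builds the carbocycle and the bridge and sets C5, C10 and C9.

**Tropone.** Tropone 4 is traced through dibromocyclopropane 3 and dihydroanisole 2 to 2,6-dimethylanisole 1.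

## Roads not taken

Alternative 1: The lactone ring is closed last. Rh2(OAc)4 would decompose the C8 diazophosphonoacetate A2 and the carbenoid would insert into a C7–H bond to give the α-phosphono lactone A1; condensation with formaldehyde would then give 31. The merit is real: the exocyclic methylene arrives by a mild olefination, cleaner than the enolate methylenation of 28, and no lactone has to be carried through earlier steps. The weak points are that A2 already contains the whole oxygen-bridged core with the C8 oxygen on the hindered face, so the main problem is untouched. The insertion must also choose one of two diastereotopic C7 hydrogens, in competition with the activated C9–H and the C–H bonds of the isovalerate. Against this the chosen plan sets the C7 configuration by a suprafacial shift whose face is fixed in 7, and it still needs a route to the core.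

Alternative 2: The oxirane C5–C10 bond of the ring-fused divinyl epoxide A4 is broken in a [3,3] shift that forms C2–C3 and gives the bis(enol ether) A3. This makes the oxygen bridge directly and would save the five steps spent here on exchanging carbon for oxygen; in that respect it is better. Its weak points are the precursor (a tetrasubstituted, ring-fused cis-dialkenyl epoxide on a cyclohexane that already carries C7–C9) and the steps after A3. The C10 methyl must be added to a bridgehead oxocarbenium ion, and reduction of the C4=C5 enol ether from its only open face puts H4 cis to H5 on the oxepane, hence the C4 methyl in the cleft, the wrong epimer. The chosen plan sets against it flat, cheap components and a defined way to set C4.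

Alternative 3: KH with 18-crown-6 would trigger the anionic oxy-Cope shift of the trans-dialkenylcyclohexanol A6 to the (E)-cyclodecenone A5, breaking C5–C10 and forming C7–C8. This road is better in two respects. C4 is set in a six-membered ring before the medium ring exists. The (E)-C9=C10 alkene is also well placed: anti opening of its epoxide at C10 by a C5 oxygen would give the bridge and the C9 hydroxyl in one step. Its weak points are that the face of that epoxidation and the C5 configuration must be relayed across a mobile ten-membered ring, and that A6 needs vicinal fully substituted carbons bearing trans alkenyl groups, one of them an enol ether. The chosen plan sets against it the rigid bicycle, in which C5, C9 and C10 are locked in one step and C7–C9 are then derived from the acetoxy group.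

Key step: step 4

Assumption: commercial 1-acetoxybuta-1,3-diene is an E/Z mixture; only the E isomer 5 is taken to react under the thermal conditions.

Step 1
Reactants: 1 2,6-dimethylanisole
Product: 2 1-methoxy-2,6-dimethylcyclohexa-1,4-diene (racemic)
Conditions: Li, NH3(l), t-BuOH, THF, −78 to −33 °C; solid NH4Cl
Reagents that add atoms: none
Why: Birch reduction of an anisole gives the 2,5-dihydro product, here with the enol ether double bond between C1 and one methylated carbon; the remaining sp3 stereocentre is lost later.

Step 2
Reactants: 2 1-methoxy-2,6-dimethylcyclohexa-1,4-diene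
Product: 3 7,7-dibromo-1-methoxy-2,6-dimethylbicyclo[4.1.0]hept-3-ene (racemic, diastereomer mixture)
Conditions: CHBr3 (1.1 equiv), KOtBu, pentane, −20 to 0 °C
Reagents that add atoms: bromoform, BrC(Br)Br
Why: Dihalocarbene cyclopropanation; the electrophilic carbene should add to the electron-rich tetrasubstituted enol ether alkene and leave the disubstituted alkene.

Step 3
Reactants: 3 7,7-dibromo-1-methoxy-2,6-dimethylbicyclo[4.1.0]hept-3-ene
Product: 4 2,6-dimethyltropone (2,6-dimethylcyclohepta-2,4,6-trien-1-one)
Conditions: pyridine, 110 °C
Reagents that add atoms: none
Why: Ring expansion of an alkoxy dihalocyclopropane: loss of bromide with cyclopropyl-to-allyl opening assisted by the methoxy group, then loss of HBr and O-demethylation of the methoxytropylium ion; all ring carbons end sp2, so the product is fixed by connectivity, with the carbene carbon as the unsubstituted α-carbon.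

Step 4
Reactants: 4 2,6-dimethyltropone; 5 (E)-1-acetoxybuta-1,3-diene
Product: 6 racemic exo adduct, 9-acetoxy-4,10-dimethylbicyclo[4.4.1]undeca-1,3,7-trien-11-one (target numbering; acetoxy on the face of the carbonyl bridge Cb)
Conditions: xylene, 140 °C, sealed tube, BHT (cat.), excess 5
Reagents that add atoms: none
Why: Thermally allowed, concerted [6π+4π] cycloaddition, suprafacial on both partners; the closest known reaction is the exo-selective thermal addition of tropone itself to 1-acetoxybutadiene. The ten-membered ring, and with it the two seven-membered rings sharing Cb, closes by intermolecular cycloaddition as C5–C6 and C9–C10 form at the termini of the tropone triene and of the s-cis diene. C5 and C10 arise by addition to one face of the planar tropone and are therefore cis across Cb. C9 is set by the E geometry of the enol acetate together with the exo transition state, in which the diene lies over the carbonyl and away from the triene, so the acetoxy group ends on the Cb face. The step needs [6+4] rather than [4+2] periselectivity, which the exo mode of tropone secures because the endo [6+4] arrangement has repulsive secondary overlap. It also needs the acetoxy terminus to bond to the methylated C2 of the tropone: the unsubstituted diene terminus carries the larger HOMO coefficient and should bond first to the unhindered tropone C7. The adduct is racemic. The temperature is kept below that at which the 1,5-diene unit could undergo Cope rearrangement.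

Step 5
Reactants: 6 racemic exo adduct
Product: 7 (5R,9S,10R)-9-acetoxy-4,10-dimethylbicyclo[4.4.1]undeca-1,3,7-trien-11-one (target numbering; unreacted enantiomer)
Conditions: Candida antarctica lipase B (immobilised), phosphate buffer pH 7/MTBE, 35 °C, run just past half conversion
Reagents that add atoms: none
Why: Lipase-catalysed kinetic resolution by enantioselective acetate hydrolysis; the empirical size rule for secondary alcohols (large quaternary C10 side against the vinylic C8 side) predicts faster hydrolysis of the (9R)-acetate, so the (9S)-acetate needed should remain and is separated from the antipodal alcohol.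

Step 6
Reactants: 7 resolved acetate
Product: 10 2-[4,10-dimethyl-11-oxobicyclo[4.4.1]undeca-1,3,8-trien-7-yl]acetic acid (target numbering; side chain on the bridge face of C7), via silyl ketene acetal 8 (not isolated), via trimethylsilyl ester 9 (not isolated)
Conditions: LDA, Me3SiCl/Et3N (premixed, internal quench), THF, −78 °C, then 60 °C; aq. HCl
Reagents that add atoms: none
Why: Ireland–Claisen rearrangement of a cyclic allylic acetate; the [3,3] shift is suprafacial, so the C7–C11 bond forms on the face that held the C9 oxygen and C7 is set from C9. The ketone at Cb cannot enolise because both α-carbons are bridgeheads, and the internal silyl quench keeps the ester enolate from adding to it.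

Step 7
Reactants: 10 Claisen acid
Product: 11 cis-fused iodolactone (lactone oxygen on C8 on the bridge face, iodine on C9 on the ring A face; ring A diene and Cb ketone intact)
Conditions: I2, NaHCO3, MeCN/H2O, 0 °C, dark
Reagents that add atoms: iodine, II
Why: Iodolactonisation; iodonium formation is reversible and only the carboxylate-assisted 5-exo anti opening at C8 is productive (C9 is neopentylic), which selects C8=C9 over the ring A diene and gives the cis γ-lactone.

Step 8
Reactants: 11 iodolactone
Product: 13 trans-fused 9-hydroxy-8,12-lactone (C7 side chain and C9 hydroxyl on the bridge face, C8 oxygen on the ring A face), via epoxy carboxylate 12 (not isolated)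
Conditions: NaOH, THF/H2O, 0 °C to rt; then aq. HCl to pH 2, rt
Reagents that add atoms: sodium hydroxide, [Na+].[OH-]
Why: Saponification frees the C8 alkoxide, which displaces the anti C9 iodide to give the 8,9-epoxide on the bridge face; on acidification the carboxylic acid opens the epoxide at C8 with inversion (5-exo; attack at C9 would need an impossible 1,3-trans bridge), setting the C8 oxygen trans to C7 and leaving the C9 hydroxyl on the bridge face.

Step 9
Reactants: 13 hydroxy lactone
Product: 14 1,2-dihydro derivative of 13 (C3=C4 retained)
Conditions: 2-nitrobenzenesulfonylhydrazide, Et3N, CH2Cl2, rt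
Reagents that add atoms: none
Why: Diimide reduction, which strongly prefers the cis-disubstituted C1=C2 over the trisubstituted C3=C4; this removes the allylic relation between C10 and ring A before the oxygen insertion.

Step 10
Reactants: 14 dihydro ketone
Product: 16 bridging lactone C10–O–C(=O)–C5 with C9 trimethylsilyl ether (C3=C4 and the γ-lactone intact), via silyl ether 15 (not isolated)
Conditions: BSA, CH2Cl2, rt; then Me3SiOOSiMe3, Me3SiOTf (cat.), CH2Cl2, −78 to −20 °C; pyridine quench
Reagents that add atoms: N,O-bis(trimethylsilyl)acetamide, CC(=N[Si](C)(C)C)O[Si](C)(C)C; bis(trimethylsilyl) peroxide, C[Si](C)(C)OO[Si](C)(C)C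
Why: Silylation masks the β-hydroxy ketone against retro-aldol cleavage; Baeyer–Villiger oxidation with the silyl peroxide does not epoxidise alkenes, and the fully substituted C10 should migrate in preference to the secondary C5, with retention, so the C10–O bond takes the place of the C10–Cb bond.

Step 11
Reactants: 16 bridging lactone
Product: 18 monocyclic hydroxy acid: (Z)-cyclodec-3-ene with C5 carboxylic acid, trans-8,12-lactone, C9 hydroxyl and C10 tertiary hydroxyl, via dilithium dicarboxylate 17 (not isolated)
Conditions: LiOH, THF/H2O, 50 °C; then aq. HCl to pH 3, 0 °C to rt
Reagents that add atoms: lithium hydroxide, [Li+].[OH-]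
Why: Saponification opens both lactones and removes the silyl group; on mild acidification only the five-membered lactone should close again, because the eight-membered bridging lactone is not reformed, and the bridge is thereby opened without touching any stereocentre.

Step 12
Reactants: 18 hydroxy acid
Product: 19 C3–C4 saturated hydroxy acid (C4 methyl cis to the C5 carboxyl on the ten-membered ring)
Conditions: H2 (1–4 atm), [Ir(cod)(PCy3)(py)]PF6 (5–10 mol %), CH2Cl2, rt
Reagents that add atoms: none
Why: Carbonyl-directed homogeneous hydrogenation: 1,3-allylic strain against C2 holds H5 in the alkene plane, so the carboxyl lies over one face and C6 with the ring body under the other; iridium bound to the carboxyl should add hydrogen to the exposed face, making H4 cis to H5, which is the C4 configuration of the target once oxygen replaces Cb.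

Step 13
Reactants: 19 saturated hydroxy acid; 20 isovaleryl chloride
Product: 22 C9 isovalerate carboxylic acid, via mixed anhydride 21 (not isolated)
Conditions: pyridine, DMAP (cat.), CH2Cl2, 0 °C to rt; then aq. NaHCO3/THF
Reagents that add atoms: none
Why: Acylation of the only secondary alcohol (the C10 alcohol is tertiary); the mixed anhydride formed at the C5 acid is hydrolysed in the work-up, and any epimerisation at C5 no longer matters because C4 is set and C5 next becomes a ketone.

Step 14
Reactants: 22 isovalerate acid
Product: 25 C5 alcohol (both C5 epimers), via Barton ester 23 (not isolated), via hydroperoxide 24 (not isolated)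
Conditions: N-hydroxypyridine-2-thione, DCC, CH2Cl2, dark; then O2, t-BuSH, hν (tungsten lamp), toluene, 10 °C; then P(OMe)3
Reagents that add atoms: dioxygen, O=O
Why: Barton decarboxylative hydroxylation: the secondary C5 radical is trapped by oxygen and the hydroperoxide is reduced; the neutral radical conditions leave the lactone, the ester and the tertiary alcohol untouched, and the C5 configuration is irrelevant.

Step 15
Reactants: 25 C5 alcohol
Product: 27 bridged hemiketal (5-hydroxy-5,10-epoxide), via hydroxy ketone 26 (not isolated)
Conditions: Dess–Martin periodinane, NaHCO3, CH2Cl2, rt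
Reagents that add atoms: none
Why: Buffered oxidation of the only secondary alcohol; a 6-hydroxycyclodecanone closes spontaneously to the transannular hemiketal, which also protects C4 from enolisation, and the C9 oxygen is blocked so only the C10 hydroxyl can add.

Step 16
Reactants: 27 hemiketal
Product: 28 11,13-dihydro-13-nor target (oxygen-bridged lactone isovalerate without the exocyclic methylene)
Conditions: Et3SiH, BF3·OEt2, CH2Cl2, −78 to 0 °C
Reagents that add atoms: none
Why: Reductive etherification: Lewis acid ionisation of the hemiketal to the bridgehead oxocarbenium ion and hydride transfer from the silane, which can only arrive from outside the bicycle, so C5 is set by the C10–O bond; esters and lactone are inert.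

Step 17
Reactants: 28 saturated lactone
Product: 31 target, via Mannich base 29 (not isolated), via ammonium iodide 30 (not isolated)
Conditions: LiHMDS (1.05 equiv), THF, −78 °C; CH2=NMe2+ I−, −78 to 0 °C; then MeI, MeOH; then aq. NaHCO3, rt
Reagents that add atoms: dimethylmethyleneammonium iodide, C=[N+](C)C.[I-]
Why: Enolate Mannich reaction followed by quaternisation and elimination (α-methylenation of a γ-lactone); with one equivalent of base the lactone, more acidic than the hindered acyclic isovalerate, should be enolised selectively, and the C11 configuration of the intermediates is lost on elimination.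

Compound list

1 | 2,6-dimethylanisole | COc1c(C)cccc1C | starting material
2 | 1-methoxy-2,6-dimethylcyclohexa-1,4-diene (racemic) | COC1=C(C)CC=CC1C | intermediate
3 | 7,7-dibromo-1-methoxy-2,6-dimethylbicyclo[4.1.0]hept-3-ene (racemic, diastereomer mixture) | COC12C(C)C=CCC1(C)C2(Br)Br | intermediate
4 | 2,6-dimethyltropone | O=C1C(C)=CC=CC(C)=C1 | intermediate
5 | (E)-1-acetoxybuta-1,3-diene | CC(=O)O/C=C/C=C | starting material
6 | racemic exo adduct, 9-acetoxy-4,10-dimethylbicyclo[4.4.1]undeca-1,3,7-trien-11-one (relative configuration shown) | O=C1[C@]2(C)C=CC=C(C)[C@H]1CC=C[C@@H]2OC(C)=O | intermediate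
7 | (5R,9S,10R) enantiomer of 6 | O=C1[C@]2(C)C=CC=C(C)[C@H]1CC=C[C@@H]2OC(C)=O | intermediate
8 | trimethylsilyl ketene acetal of 7 | O=C1[C@]2(C)C=CC=C(C)[C@H]1CC=C[C@@H]2OC(=C)O[Si](C)(C)C | intermediate (not isolated)
9 | trimethylsilyl ester of 10 | O=C1[C@]2(C)C=CC=C(C)[C@H]1C[C@H](CC(=O)O[Si](C)(C)C)C=C2 | intermediate (not isolated)
10 | C7 acetic acid with C8=C9, side chain on the bridge face | O=C1[C@]2(C)C=CC=C(C)[C@H]1C[C@H](CC(=O)O)C=C2 | intermediate
11 | cis-fused 9-iodo-8,12-lactone | O=C1[C@]2(C)C=CC=C(C)[C@H]1C[C@@H]3CC(=O)O[C@@H]3[C@H]2I | intermediate
12 | sodium salt of the 8,9-epoxy acid (oxirane on the bridge face) | O=C1[C@]2(C)C=CC=C(C)[C@H]1C[C@H](CC(=O)[O-])[C@@H]3O[C@@H]32.[Na+] | intermediate (not isolated)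
13 | trans-fused 9-hydroxy-8,12-lactone, ring A diene and Cb ketone intact | O=C1[C@]2(C)C=CC=C(C)[C@H]1C[C@@H]3CC(=O)O[C@H]3[C@@H]2O | intermediate
14 | 1,2-dihydro-13 | O=C1[C@]2(C)CCC=C(C)[C@H]1C[C@@H]3CC(=O)O[C@H]3[C@@H]2O | intermediate
15 | C9 trimethylsilyl ether of 14 | O=C1[C@]2(C)CCC=C(C)[C@H]1C[C@@H]3CC(=O)O[C@H]3[C@@H]2O[Si](C)(C)C | intermediate (not isolated)
16 | bridging lactone (C10–O–CO–C5), C9 trimethylsilyl ether | O=C1O[C@]2(C)CCC=C(C)[C@H]1C[C@@H]3CC(=O)O[C@H]3[C@@H]2O[Si](C)(C)C | intermediate
17 | dilithium salt of the fully ring-opened triol diacid | [Li+].[Li+].[O-]C(=O)[C@@H]1C[C@H](CC(=O)[O-])[C@@H](O)[C@H](O)[C@](C)(O)CCC=C1C | intermediate (not isolated)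
18 | monocyclic hydroxy acid with C3=C4 and trans-8,12-lactone | OC(=O)[C@@H]1C[C@@H]2CC(=O)O[C@H]2[C@H](O)[C@](C)(O)CCC=C1C | intermediate
19 | C4-saturated hydroxy acid | OC(=O)[C@@H]1C[C@@H]2CC(=O)O[C@H]2[C@H](O)[C@](C)(O)CCC[C@@H]1C | intermediate
20 | isovaleryl chloride | CC(C)CC(Cl)=O | starting material
21 | mixed isovaleric anhydride of 22 | CC(C)CC(=O)OC(=O)[C@@H]1C[C@@H]2CC(=O)O[C@H]2[C@H](OC(=O)CC(C)C)[C@](C)(O)CCC[C@@H]1C | intermediate (not isolated)
22 | C9 isovalerate, C5 carboxylic acid | OC(=O)[C@@H]1C[C@@H]2CC(=O)O[C@H]2[C@H](OC(=O)CC(C)C)[C@](C)(O)CCC[C@@H]1C | intermediate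
23 | N-acyloxypyridine-2-thione (Barton ester) of 22 | S=C1C=CC=CN1OC(=O)[C@@H]1C[C@@H]2CC(=O)O[C@H]2[C@H](OC(=O)CC(C)C)[C@](C)(O)CCC[C@@H]1C | intermediate (not isolated)
24 | C5 hydroperoxide (C5 epimers) | OOC1C[C@@H]2CC(=O)O[C@H]2[C@H](OC(=O)CC(C)C)[C@](C)(O)CCC[C@@H]1C | intermediate (not isolated)
25 | C5 alcohol (C5 epimers) | OC1C[C@@H]2CC(=O)O[C@H]2[C@H](OC(=O)CC(C)C)[C@](C)(O)CCC[C@@H]1C | intermediate
26 | C5 ketone, C10 hydroxyl (open form) | O=C1C[C@@H]2CC(=O)O[C@H]2[C@H](OC(=O)CC(C)C)[C@](C)(O)CCC[C@@H]1C | intermediate (not isolated)
27 | bridged hemiketal (5-hydroxy-5,10-epoxide) | C1C(=O)O[C@@H]2[C@@H]1C[C@@]1(O)O[C@](C)(CCC[C@@H]1C)[C@H]2OC(=O)CC(C)C | intermediate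
28 | oxygen-bridged lactone isovalerate lacking the exocyclic methylene | C1C(=O)O[C@@H]2[C@@H]1C[C@H]1O[C@](C)(CCC[C@@H]1C)[C@H]2OC(=O)CC(C)C | intermediate
29 | α-(dimethylaminomethyl) lactone (C11 epimers) | CN(C)CC1C(=O)O[C@@H]2[C@@H]1C[C@H]1O[C@](C)(CCC[C@@H]1C)[C@H]2OC(=O)CC(C)C | intermediate (not isolated)
30 | trimethylammoniomethyl lactone iodide | C[N+](C)(C)CC1C(=O)O[C@@H]2[C@@H]1C[C@H]1O[C@](C)(CCC[C@@H]1C)[C@H]2OC(=O)CC(C)C.[I-] | intermediate (not isolated)
31 | CNP0274454.1 | C=C1C(=O)O[C@@H]2[C@@H]1C[C@H]1O[C@](C)(CCC[C@@H]1C)[C@H]2OC(=O)CC(C)C | target

Total step count: 17. Longest linear sequence: 17 steps, from 1 to 31 (5 and 20 are purchased).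

Least certain steps

Step 4 (key step). The likely failure is loss of regiocontrol or periselectivity: the crowded bond between the acetoxy-bearing terminus and the methylated tropone carbon may form too slowly, so that the reversed regioisomer or [4+2] adducts compete. The fallback sets out from 4 and returns at 6. The more polarised, commercial (E)-1-(trimethylsilyloxy)buta-1,3-diene is used in place of 5, so that bond formation becomes more asynchronous and starts at the unhindered tropone carbon; this should give the silyl ether adduct F1. Mild acid then frees the alcohol F2, and Ac2O with pyridine and DMAP gives 6.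

Step 10. Two things may go wrong: the hindered ketone may react sluggishly with the silyl peroxide, or the allylic C5 may migrate in competition with C10. The fallback sets out from 14 and returns at 18. Excess m-CPBA with NaHCO3 first epoxidises C3=C4 from the bridge face to the epoxy ketone F5, which removes the allylic character of C5, and then effects a conventional Baeyer–Villiger oxidation with C10 migration to the epoxy bis-lactone F6. Stereospecific deoxygenation with WCl6/n-BuLi restores the alkene in the bis-lactone F7, which is saponified and re-lactonised as in step 11 to give 18.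

Step 12. Facial selectivity may be poor if the ten-membered ring populates a second rotamer about C4–C5 or if the C10 hydroxyl competes as directing group. The fallback sets out from 18 and returns at 19, and replaces substrate control by catalyst control. The acid is converted with BnBr and K2CO3 into the benzyl ester F8, the alkene is reduced with a chiral iridium phosphinooxazoline catalyst, [Ir(cod)(tBu-PHOX)]BArF, whose enantiomer is chosen to give the benzyl ester F9 with the required C4 configuration, and hydrogenolysis over Pd/C gives 19.

Step 8. The intramolecular opening needs a strained trajectory (side chain on one face, attack from the other), so it may be slow, and water may then attack unselectively or the epoxide may rearrange toward the neighbouring ketone. The fallback sets out from 11 and returns at 13, and separates the two events. K2CO3 in MeOH gives the epoxy methyl ester F3, aqueous HClO4 in THF opens the epoxide with water at the less hindered C8 to the diol ester F4, and TsOH closes the C8 hydroxyl onto the ester to give 13.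

Step 16. Ionisation at the bridgehead may be slow because the oxocarbenium ion is twisted, and the open hydroxy ketone may then be reduced to a diol instead. The fallback sets out from 27 and returns at 28, and avoids the cation. The hemiketal hydroxyl is acylated with methyl oxalyl chloride and DMAP to the methyl oxalate F10, and Bu3SnH with AIBN in refluxing toluene removes it through the bridgehead α-alkoxy radical, which takes hydrogen from outside.

Step 17. Enolisation may not discriminate well enough between the lactone and the isovalerate, leading to methylenation or Claisen chemistry at the side-chain ester. The fallback sets out from 28 and returns at 31, and avoids an amide base. Carboxylation with MeOMgOCO2Me in DMF, which acts on lactones but not on simple esters, gives the α-carboxy lactone F11, and aqueous formaldehyde with Et2NH brings about the decarboxylative Mannich methylenation to 31.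

Further compounds

F1 | step 4 | racemic 9-trimethylsilyloxy-4,10-dimethylbicyclo[4.4.1]undeca-1,3,7-trien-11-one (exo) | O=C1[C@]2(C)C=CC=C(C)[C@H]1CC=C[C@@H]2O[Si](C)(C)C
F2 | step 4 | racemic 9-hydroxy-4,10-dimethylbicyclo[4.4.1]undeca-1,3,7-trien-11-one (exo) | O=C1[C@]2(C)C=CC=C(C)[C@H]1CC=C[C@@H]2O
F3 | step 8 | methyl ester of the 8,9-epoxy acid (oxirane on the bridge face) | O=C1[C@]2(C)C=CC=C(C)[C@H]1C[C@H](CC(=O)OC)[C@@H]3O[C@@H]32
F4 | step 8 | methyl ester of the trans-8,9-diol (C8 hydroxyl on the ring A face, C9 hydroxyl on the bridge face) | O=C1[C@]2(C)C=CC=C(C)[C@H]1C[C@H](CC(=O)OC)[C@@H](O)[C@@H]2O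
F5 | step 10 | 3,4-epoxide of 14 (oxirane on the bridge face) | O=C1[C@]2(C)CC[C@@H]3O[C@]3(C)[C@H]1C[C@@H]4CC(=O)O[C@H]4[C@@H]2O
F6 | step 10 | 3,4-epoxy bridging lactone | O=C1O[C@]2(C)CC[C@@H]3O[C@]3(C)[C@H]1C[C@@H]4CC(=O)O[C@H]4[C@@H]2O
F7 | step 10 | bridging lactone with C3=C4 and free C9 hydroxyl | O=C1O[C@]2(C)CCC=C(C)[C@H]1C[C@@H]3CC(=O)O[C@H]3[C@@H]2O
F8 | step 12 | benzyl ester of 18 | O=C(OCc1ccccc1)[C@@H]1C[C@@H]2CC(=O)O[C@H]2[C@H](O)[C@](C)(O)CCC=C1C
F9 | step 12 | benzyl ester of 19 | O=C(OCc1ccccc1)[C@@H]1C[C@@H]2CC(=O)O[C@H]2[C@H](O)[C@](C)(O)CCC[C@@H]1C
F10 | step 16 | methyl oxalate of hemiketal 27 | C1C(=O)O[C@@H]2[C@@H]1C[C@@]1(OC(=O)C(=O)OC)O[C@](C)(CCC[C@@H]1C)[C@H]2OC(=O)CC(C)C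
F11 | step 17 | α-carboxy lactone of 28 (C11 epimers) | OC(=O)C1C(=O)O[C@@H]2[C@@H]1C[C@H]1O[C@](C)(CCC[C@@H]1C)[C@H]2OC(=O)CC(C)C
A1 | alternative 1 | α-diethylphosphono trans-lactone on the complete oxygen-bridged core | CCOP(=O)(OCC)[C@H]1C(=O)O[C@@H]2[C@@H]1C[C@H]1O[C@](C)(CCC[C@@H]1C)[C@H]2OC(=O)CC(C)C
A2 | alternative 1 | C8 diazo(diethylphosphono)acetate of the oxygen-bridged core with C9 isovalerate | CCOP(=O)(OCC)C(=[N+]=[N-])C(=O)O[C@@H]2CC[C@H]1O[C@](C)(CCC[C@@H]1C)[C@H]2OC(=O)CC(C)C
A3 | alternative 2 | 11-oxabicyclo[4.4.1]undecadiene with C4=C5 and C1=C10 enol ethers, lactone and C9 silyl ether | CC1=C2C[C@@H]3CC(=O)O[C@H]3[C@H](O[Si](C)(C)C(C)(C)C)C(=CCC1)O2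
A4 | alternative 2 | cyclohexane-fused oxirane with isopropenyl on C5 and vinyl on C10 (oxirane face not specified) | CC(=C)C12C[C@@H]3CC(=O)O[C@H]3[C@H](O[Si](C)(C)C(C)(C)C)C1(C=C)O2
A5 | alternative 3 | (E)-cyclodec-5-enone with C7 silyloxyethyl and C8 benzyloxy groups | O=C1C[C@H](CCO[Si](C)(C)C(C)(C)C)[C@@H](OCc2ccccc2)/C=C(C)/CCC[C@@H]1C
A6 | alternative 3 | trans-1,2-dialkenylcyclohexanol (alkenyl groups trans; relation of the ring centres to those of A5 not fixed here) | C[C@@H]1CCC[C@@](C)(/C=C/OCc2ccccc2)[C@]1(O)/C=C/CCO[Si](C)(C)C(C)(C)C
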